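**Plan**

- Retrosynthesis: the last operation cuts O1'–C2, C2–C3, C1–C6 and C4–C7 of the spiro-norbornane (bicycloheptane numbering) at once and unfolds the tricycle to an acyclic allylic diphosphate, a geranyl diphosphate whose C3 methyl group carries the (S)-CH(i-Bu)Ar unit.
- Feature that allows this: the 3,3-dimethylnorbornane whose C2 bears both O1' and the C3' methylene of the chroman is a camphyl cation, the ion camphene synthases make from a geranyl chain, trapped at C2 by the phenol oxygen on the endo face (syn to C5–C6).
- Further cuts: C1–O (diphosphate for chloride), the C3–C4 bond of the chain (alkyl cuprate + 2-ynoate), the alkyne carbons (aldehyde homologation, carboxylation) and the aryl–CH bond (phenol + enal).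
- Forward order: enal, aryl-bearing stereocentre, alkyne, diformylation and masking, ynoate, trisubstituted alkene, allylic alcohol, triphenol, chloride, diphosphate; the cyclohexene, the second carbocycle and the pyran then close in this order in one enzymatic step.
- Stereochemistry: C4' from the amine catalyst (step 2), the alkene geometry from syn-carbocupration (step 7), C1, C2 and C4 of the norbornane from the fold of the cyclase (step 12).

Key step: step 12

Remark: the diphosphate of step 11 would be handled as its ammonium salt and is drawn as the free acid; the (2Z) descriptor used from step 7 onward denotes the geranyl-type geometry (4-methylpent-3-enyl chain trans to C1), because the arylalkyl branch outranks that chain.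

**Route**

Step 1
Reactants: 1 isovaleraldehyde (3-methylbutanal)
Product: 2 (2E)-5-methylhex-2-enal
Conditions: Ph3P=CHCHO, toluene, 80 °C; 1 in excess
Reagents that add atoms: (triphenylphosphoranylidene)acetaldehyde, O=CC=P(c1ccccc1)(c1ccccc1)c1ccccc1
Why: A Wittig reaction of the stabilised formylmethylene ylide with an aliphatic aldehyde gives the (E)-enal, and the excess of volatile 1 suppresses a second homologation.

Step 2
Reactants: 2 (2E)-5-methylhex-2-enal; 3 3,5-dimethoxyphenol
Product: 4 (4S)-5,7-dimethoxy-4-(2-methylpropyl)-3,4-dihydro-2H-chromen-2-ol (lactol, both C2 epimers)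
Conditions: (R)-2-[diphenyl(trimethylsilyloxy)methyl]pyrrolidine (20 mol%), PhCO2H (20 mol%), toluene, 0 °C; 3 in excess
Reagents that add atoms: none
Why: In this iminium-catalysed Friedel–Crafts alkylation with hemiacetal closure, the carbon ortho to the phenol hydroxyl adds to the β-carbon of the (E)-iminium ion on the face left open by the diphenyl(silyloxy)methyl group of the (R)-catalyst, which should set C4 as (S), and the lactol ring then ties up the aldehyde.

Step 3
Reactants: 4 lactol
Product: 6 1,3,5-trimethoxy-2-[(4S)-6-methylhept-1-yn-4-yl]benzene, via alkynyl phenol 5 (not isolated)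
Conditions: dimethyl (1-diazo-2-oxopropyl)phosphonate, K2CO3, MeOH, 0 °C → rt; then MeI, DMF, 40 °C
Reagents that add atoms: dimethyl (1-diazo-2-oxopropyl)phosphonate, COP(=O)(OC)C(=[N+]=[N-])C(C)=O; iodomethane, CI
Why: Base opens the lactol to the hydroxy aldehyde, which undergoes Ohira–Bestmann alkynylation, and the phenoxide left behind is O-methylated in the same flask (Williamson ether synthesis), the stereocentre being β to the carbonyl group and unable to epimerise.

Step 4
Reactants: 6 trimethoxyaryl alkyne
Product: 7 2,4,6-trimethoxy-5-[(4S)-6-methylhept-1-yn-4-yl]benzene-1,3-dicarbaldehyde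
Conditions: Cl2CHOMe, TiCl4, CH2Cl2, −78 → −20 °C; ice–water
Reagents that add atoms: dichloromethyl methyl ether, COC(Cl)Cl; water, O
Why: Rieche formylation should occur twice because each free ring position lies between two methoxy groups, while the terminal alkyne is far too weak a nucleophile to compete with the arene.

Step 5
Reactants: 7 dialdehyde
Product: 8 1,3-bis(dimethoxymethyl)-2,4,6-trimethoxy-5-[(4S)-6-methylhept-1-yn-4-yl]benzene
Conditions: HC(OMe)3, MeOH, p-TsOH (cat.), rt; Et3N quench
Reagents that add atoms: trimethyl orthoformate, COC(OC)OC; methanol, CO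
Why: Acid-catalysed acetalisation with the orthoformate as water scavenger masks both aldehydes against the organolithium, organocopper and hydride reagents that follow.

Step 6
Reactants: 8 bis-acetal alkyne
Product: 9 methyl (5S)-5-[3,5-bis(dimethoxymethyl)-2,4,6-trimethoxyphenyl]-7-methyloct-2-ynoate
Conditions: n-BuLi, THF, −78 °C; ClCO2Me, −78 → 0 °C
Reagents that add atoms: methyl chloroformate, COC(Cl)=O
Why: Deprotonation of the terminal alkyne and C-acylation of the lithium acetylide with a chloroformate is the standard route to a 2-ynoate, and acetals and aryl ethers are inert to it.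

Step 7
Reactants: 9 ynoate; 10 5-bromo-2-methylpent-2-ene
Product: 12 methyl (2Z)-3-{(2S)-2-[3,5-bis(dimethoxymethyl)-2,4,6-trimethoxyphenyl]-4-methylpentyl}-7-methylocta-2,6-dienoate, via homoprenyl Grignard reagent 11 (not isolated)
Conditions: 10, Mg, THF, rt; CuBr·SMe2 (0.5 equiv per 11), THF, −78 °C; then 9, −78 °C; MeOH then aq. NH4Cl at −78 °C
Reagents that add atoms: none
Why: Syn-carbocupration of the ynoate by the magnesium dialkylcuprate at low temperature and protonation of the alkenylcopper with retention (conjugate addition of an organocuprate to an alkynoate) place the new 4-methylpent-3-enyl group trans to the ester, which is the geranyl-type geometry.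

Step 8
Reactants: 12 enoate
Product: 14 (2Z)-3-[(2S)-2-(3,5-diformyl-2,4,6-trimethoxyphenyl)-4-methylpentyl]-7-methylocta-2,6-dien-1-ol, via acetal-protected allylic alcohol 13 (not isolated)
Conditions: i-Bu2AlH, CH2Cl2, −78 °C; aq. potassium sodium tartrate; then pyridinium p-toluenesulfonate, acetone–H2O, rt
Reagents that add atoms: water, O
Why: Diisobutylaluminium hydride reduces the enoate 1,2 to the allylic alcohol at low temperature without touching the acetals, and mild aqueous acid then hydrolyses the electron-rich aryl acetals faster than it can ionise the allylic alcohol, the phenols still being capped.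

Step 9
Reactants: 14 trimethoxy dialdehyde alcohol
Product: 15 (2Z)-3-[(2S)-2-(3,5-diformyl-2,4,6-trihydroxyphenyl)-4-methylpentyl]-7-methylocta-2,6-dien-1-ol
Conditions: NaSEt (excess), DMF, 110 °C; then AcOH, 0 °C
Reagents that add atoms: none
Why: Nucleophilic (SN2) demethylation by thiolate should reach all three ethers because each is ortho or para to a formyl group and leaves as a stabilised phenoxide, and the basic medium spares the alkenes and the allylic alcohol that a Lewis acid would ionise.

Step 10
Reactants: 15 triphenol allylic alcohol
Product: 16 (2Z)-1-chloro-3-[(2S)-2-(3,5-diformyl-2,4,6-trihydroxyphenyl)-4-methylpentyl]-7-methylocta-2,6-diene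
Conditions: NCS, Me2S, CH2Cl2, −30 → 0 °C; cold aqueous work-up, used crude at once
Reagents that add atoms: N-chlorosuccinimide, O=C1CCC(=O)N1Cl
Why: Corey–Kim chlorination converts the primary allylic alcohol into the chloride through an alkoxysulfonium ion without acid and without allylic transposition, and the hydrogen-bonded phenols, which have no free ortho or para position, are returned unchanged on work-up.

Step 11
Reactants: 16 allylic chloride
Product: 17 (2Z)-3-[(2S)-2-(3,5-diformyl-2,4,6-trihydroxyphenyl)-4-methylpentyl]-7-methylocta-2,6-dien-1-yl trihydrogen diphosphate (ammonium salt)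
Conditions: (n-Bu4N)3HP2O7 (3 equiv), MeCN, 0 °C → rt; cation exchange to the ammonium form (aq. NH4HCO3); reversed-phase chromatography; lyophilisation
Reagents that add atoms: tris(tetrabutylammonium) hydrogen diphosphate, CCCC[N+](CCCC)(CCCC)CCCC.CCCC[N+](CCCC)(CCCC)CCCC.CCCC[N+](CCCC)(CCCC)CCCC.OP(=O)([O-])OP(=O)([O-])[O-]
Why: SN2 displacement of a primary allylic chloride by the diphosphate anion in acetonitrile is the standard preparation of prenyl diphosphates, and the excess of the salt should outpace attack by the weakly nucleophilic, formyl-chelated phenoxide.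

Step 12
Reactants: 17 diphosphate
Product: 18 (1R,2R,4S,4'S)-5',7'-dihydroxy-3,3-dimethyl-4'-(2-methylpropyl)-3',4'-dihydrospiro[bicyclo[2.2.1]heptane-2,2'-chromene]-6',8'-dicarbaldehyde (target)
Conditions: engineered (−)-camphene synthase variant (class 1 monoterpene cyclase, pocket enlarged for the C3 side chain), MgCl2, HEPES buffer pH 7.2, 30 °C; then pH 5, EtOAc extraction
Reagents that add atoms: none
Why: Proposed new method: the magnesium-bound diphosphate of 17 is ionised, returned to C3 (linalyl-type isomer) and ionised again from the cisoid conformer, after which C6 of the C6=C7 alkene attacks C1 and closes the cyclohexene (six-membered ring, the alkene staying outside it so that the charge moves to exocyclic C7), C3 of the new ring alkene bonds to C7 in a transannular anti-Markovnikov closure that completes the bicyclo[2.2.1] frame and leaves a bornyl-type cation at C2, a Wagner–Meerwein shift of C4 from C3 to C2 gives the tertiary camphyl-type cation at C3, and the ortho phenol oxygen captures it to close the six-membered pyran (chain numbered as in geranyl diphosphate). The closest known reaction type is the cyclisation of geranyl diphosphate to camphene and bornyl diphosphate by class 1 monoterpene synthases, together with the turnover of modified prenyl diphosphates by such cyclases; new are the large substituent on the C3 methyl group and a phenol as the terminating nucleophile. The two bridgehead centres (chain C2 and C6) are set by the helical fold in which the active site binds the chain, here the fold that leads to (−)-camphene from the natural substrate, and the spiro centre (chain C3) by the face on which the pocket holds the phenol, which must be the endo face that C4 has just left, whereas the free cation is trapped on the exo face in solution. The (S) centre from step 2 is not touched and has to be accommodated as a spectator substituent. The step needs the carbocyclisations and the shift to outrun early closure of the phenol onto C3 of the allylic cation, capture by water and proton loss. The substrate supports this because its only internal nucleophile is an oxygen tied to C3 by a two-carbon tether (only the six-membered ether can form), this oxygen is tempered by its hydrogen bond to the ortho formyl group, the arene has no free position for C-alkylation, and the side chain grows from the very methyl group that the parent enzyme deprotonates, so the phenol sits where chain termination normally takes place.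

**Compound list**

1 | isovaleraldehyde (3-methylbutanal) | CC(C)CC=O | starting material
2 | (2E)-5-methylhex-2-enal | CC(C)C/C=C/C=O | intermediate
3 | 3,5-dimethoxyphenol | COc1cc(O)cc(OC)c1 | starting material
4 | (4S)-5,7-dimethoxy-4-(2-methylpropyl)-3,4-dihydro-2H-chromen-2-ol (C2 epimers) | CC(C)C[C@H]1CC(O)Oc2cc(OC)cc(OC)c21 | intermediate
5 | 3,5-dimethoxy-2-[(4S)-6-methylhept-1-yn-4-yl]phenol | C#CC[C@H](CC(C)C)c1c(O)cc(OC)cc1OC | intermediate (not isolated)
6 | 1,3,5-trimethoxy-2-[(4S)-6-methylhept-1-yn-4-yl]benzene | C#CC[C@H](CC(C)C)c1c(OC)cc(OC)cc1OC | intermediate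
7 | 2,4,6-trimethoxy-5-[(4S)-6-methylhept-1-yn-4-yl]benzene-1,3-dicarbaldehyde | C#CC[C@H](CC(C)C)c1c(OC)c(C=O)c(OC)c(C=O)c1OC | intermediate
8 | 1,3-bis(dimethoxymethyl)-2,4,6-trimethoxy-5-[(4S)-6-methylhept-1-yn-4-yl]benzene | C#CC[C@H](CC(C)C)c1c(OC)c(C(OC)OC)c(OC)c(C(OC)OC)c1OC | intermediate
9 | methyl (5S)-5-[3,5-bis(dimethoxymethyl)-2,4,6-trimethoxyphenyl]-7-methyloct-2-ynoate | COC(=O)C#CC[C@H](CC(C)C)c1c(OC)c(C(OC)OC)c(OC)c(C(OC)OC)c1OC | intermediate
10 | 5-bromo-2-methylpent-2-ene | CC(C)=CCCBr | starting material
11 | (4-methylpent-3-en-1-yl)magnesium bromide | CC(C)=CCC[Mg]Br | intermediate (not isolated)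
12 | methyl (2Z)-3-{(2S)-2-[3,5-bis(dimethoxymethyl)-2,4,6-trimethoxyphenyl]-4-methylpentyl}-7-methylocta-2,6-dienoate | CC(C)=CCC/C(=C/C(=O)OC)C[C@H](CC(C)C)c1c(OC)c(C(OC)OC)c(OC)c(C(OC)OC)c1OC | intermediate
13 | (2Z)-3-{(2S)-2-[3,5-bis(dimethoxymethyl)-2,4,6-trimethoxyphenyl]-4-methylpentyl}-7-methylocta-2,6-dien-1-ol | CC(C)=CCC/C(=C/CO)C[C@H](CC(C)C)c1c(OC)c(C(OC)OC)c(OC)c(C(OC)OC)c1OC | intermediate (not isolated)
14 | (2Z)-3-[(2S)-2-(3,5-diformyl-2,4,6-trimethoxyphenyl)-4-methylpentyl]-7-methylocta-2,6-dien-1-ol | CC(C)=CCC/C(=C/CO)C[C@H](CC(C)C)c1c(OC)c(C=O)c(OC)c(C=O)c1OC | intermediate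
15 | (2Z)-3-[(2S)-2-(3,5-diformyl-2,4,6-trihydroxyphenyl)-4-methylpentyl]-7-methylocta-2,6-dien-1-ol | CC(C)=CCC/C(=C/CO)C[C@H](CC(C)C)c1c(O)c(C=O)c(O)c(C=O)c1O | intermediate
16 | (2Z)-1-chloro-3-[(2S)-2-(3,5-diformyl-2,4,6-trihydroxyphenyl)-4-methylpentyl]-7-methylocta-2,6-diene | CC(C)=CCC/C(=C/CCl)C[C@H](CC(C)C)c1c(O)c(C=O)c(O)c(C=O)c1O | intermediate
17 | (2Z)-3-[(2S)-2-(3,5-diformyl-2,4,6-trihydroxyphenyl)-4-methylpentyl]-7-methylocta-2,6-dien-1-yl trihydrogen diphosphate | CC(C)=CCC/C(=C/COP(=O)(O)OP(=O)(O)O)C[C@H](CC(C)C)c1c(O)c(C=O)c(O)c(C=O)c1O | intermediate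
18 | (1R,2R,4S,4'S)-5',7'-dihydroxy-3,3-dimethyl-4'-(2-methylpropyl)-3',4'-dihydrospiro[bicyclo[2.2.1]heptane-2,2'-chromene]-6',8'-dicarbaldehyde | CC(C)C[C@H]1C[C@@]2(Oc3c(C=O)c(O)c(C=O)c(O)c31)[C@@H]1CC[C@@H](C1)C2(C)C | target

**Count**

Total step count: 12. Longest linear sequence: 12 steps (1 to 18); 3 and 10 are bought and enter in steps 2 and 7.

**Steps most likely to fail**

1. Step 12. The cyclase may not turn over the enlarged substrate, the phenol may close early onto the allylic cation, the cation may lose a proton or take up water before the shift, or the oxygen may be captured on the exo face. The fallback is the hetero-Diels–Alder reaction of an ortho-quinone methide with camphene, which is known chemistry for formylphloroglucinol–terpene adducts. It sets out from isovaleraldehyde 1. Knoevenagel condensation of 1 with purchased 2,4,6-trihydroxybenzene-1,3-dicarbaldehyde (O=Cc1c(O)cc(O)c(C=O)c1O; NaOAc, AcOH, 80 °C) in the presence of purchased (1S,4R)-(−)-camphene (C=C1[C@@H]2CC[C@@H](C2)C1(C)C) would form the ortho-quinone methide 2,4-dihydroxy-5-(3-methylbutylidene)-6-oxocyclohexa-1,3-diene-1,3-dicarbaldehyde F1 in the flask. Its C=C–C=O unit adds across the exocyclic alkene of camphene with the oxygen bonding to the ring carbon, and the sequence comes back to the route at 18. This fallback has no control over C4' and needs attack on the endo face of camphene, whereas camphene usually reacts on its exo face, so 18 would have to be separated from up to three diastereomers by preparative HPLC and may be a minor component.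

2. Step 11. Intramolecular O-alkylation by the neighbouring phenoxide, or ionisation of the allylic chloride during handling, may outrun the diphosphate displacement. The fallback sets out from alcohol 15 and comes back at 17 without passing through 16. Trichloroacetonitrile and bis(triethylammonium) hydrogen phosphate in MeCN phosphorylate the alcohol directly; the phosphate is activated as an imidoyl phosphate, so no allylic electrophile is formed. The diphosphate is then separated from mono- and triphosphate by ion-exchange chromatography. No new compound arises (F0).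

3. Step 2. Enantiofacial control with an aliphatic enal may be poor, the phenol may react para to its hydroxyl, or it may be alkylated twice. The fallback sets the centre with an oxazolidinone auxiliary; it sets out from enal 2 and comes back at alkyne 6.
   - Pinnick oxidation of 2 (NaClO2, NaH2PO4, 2-methylbut-2-ene, t-BuOH–H2O) gives (2E)-5-methylhex-2-enoic acid F2.
   - The mixed pivalic anhydride of F2 (PivCl, Et3N) acylates lithiated (4R)-4-phenyl-1,3-oxazolidin-2-one to give (4R)-3-[(2E)-5-methylhex-2-enoyl]-4-phenyl-1,3-oxazolidin-2-one F3.
   - The aryl cuprate from purchased (2,4,6-trimethoxyphenyl)magnesium bromide and CuBr·SMe2 (THF, −40 °C) adds to the β-carbon anti to the phenyl group of the magnesium-chelated s-cis imide, to give (4R)-3-[(3S)-5-methyl-3-(2,4,6-trimethoxyphenyl)hexanoyl]-4-phenyl-1,3-oxazolidin-2-one F4.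
   - LiBH4 (THF, one equivalent of water) releases the auxiliary and gives (3S)-5-methyl-3-(2,4,6-trimethoxyphenyl)hexan-1-ol F5.
   - Dess–Martin periodinane gives (3S)-5-methyl-3-(2,4,6-trimethoxyphenyl)hexanal F6, and Ohira–Bestmann alkynylation (K2CO3, MeOH) then gives 6.

Further compounds
F1 | step 12 | 2,4-dihydroxy-5-(3-methylbutylidene)-6-oxocyclohexa-1,3-diene-1,3-dicarbaldehyde (ortho-quinone methide, not isolated) | CC(C)CC=C1C(=O)C(C=O)=C(O)C(C=O)=C1O
F0 | step 11 | none | none
F2 | step 2 | (2E)-5-methylhex-2-enoic acid | CC(C)C/C=C/C(=O)O
F3 | step 2 | (4R)-3-[(2E)-5-methylhex-2-enoyl]-4-phenyl-1,3-oxazolidin-2-one | CC(C)C/C=C/C(=O)N1[C@H](c2ccccc2)COC1=O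
F4 | step 2 | (4R)-3-[(3S)-5-methyl-3-(2,4,6-trimethoxyphenyl)hexanoyl]-4-phenyl-1,3-oxazolidin-2-one | O=C(C[C@H](CC(C)C)c1c(OC)cc(OC)cc1OC)N1[C@H](c2ccccc2)COC1=O
F5 | step 2 | (3S)-5-methyl-3-(2,4,6-trimethoxyphenyl)hexan-1-ol | OCC[C@H](CC(C)C)c1c(OC)cc(OC)cc1OC
F6 | step 2 | (3S)-5-methyl-3-(2,4,6-trimethoxyphenyl)hexanal | O=CC[C@H](CC(C)C)c1c(OC)cc(OC)cc1OC
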